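## Retrosynthetic overview
1. 26 ⇐ 25 ⇐ 24: the epimerisable α-methyl ketone is carried as a TES-protected carbinol and unmasked in the last two steps.
2. Cyclohexadiene (second and last ring) ⇐ thermal disrotatory 6π closure of the (2E,4Z,6E,8E)-tetraenyl pyrone 23. This forms the C1–C6 bond with pyrone and alkenyl chain cis.
3. 23 ⇐ Suzuki coupling of the pyrone (E)-vinylboronate 22 with the (Z)-trienyl iodide 10.
4. 10 ⇐ Zhao iodo-olefination ⇐ two formyl-ylide Wittig homologations ⇐ Evans syn aldol of 1 with propanal, which sets the side-chain centre.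
5. 22 ⇐ γ-pyrone (first ring): β-keto ester dianion plus (E)-3-iodo-2-methylacrolein, then oxidation, DBU lactonisation, O-methylation and borylation.

Assumption: the remote side-chain centres bias the ring closure only weakly (about 1:1), so step 15 is planned at 50 % yield or less, and 24 is taken to be separable from its ring diastereomer by HPLC.

## Route

Step 1
Reactants: 1 (S)-4-benzyl-3-propionyl-1,3-oxazolidin-2-one; 2 propanal
Product: 4 (S)-4-benzyl-3-[(2S,3R)-3-hydroxy-2-methylpentanoyl]-1,3-oxazolidin-2-one, via (Z)-di-n-butylboron enolate 3 (not isolated)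
Conditions: n-Bu2BOTf, Et3N, CH2Cl2, 0 °C; 2, −78 → 0 °C; then pH 7 buffer, MeOH, 30 % H2O2, 0 °C
Reagents that add atoms: none
Why: Evans syn aldol: the (Z)-boron enolate 3 reacts through a Zimmerman–Traxler chair on the face opposite the benzyl group, which sets C2 as S (the later C4′ of the target) and C3 as R with >95:5 dr.

Step 2
Reactants: 4 aldol adduct
Product: 5 (2S,3R)-3-hydroxy-N-methoxy-N,2-dimethylpentanamide
Conditions: MeNH(OMe)·HCl, AlMe3, THF, −20 → 0 °C; 0.5 M HCl quench
Reagents that add atoms: N,O-dimethylhydroxylamine hydrochloride, CNOC.Cl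
Why: Weinreb aminolysis: the aluminium amide attacks the exocyclic imide carbonyl, helped by the free β-hydroxyl, and releases the auxiliary without touching either stereocentre.

Step 3
Reactants: 5 hydroxy Weinreb amide
Product: 6 (2S,3R)-N-methoxy-N,2-dimethyl-3-(triethylsilyloxy)pentanamide
Conditions: TESCl, imidazole, DMF, 0 °C → rt
Reagents that add atoms: chlorotriethylsilane, CC[Si](Cl)(CC)CC
Why: Silyl ether formation masks the future ketone as a carbinol, so the neighbouring methyl-bearing centre cannot enolise in the basic and thermal steps that follow, and TES comes off later under almost neutral conditions.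

Step 4
Reactants: 6 TES Weinreb amide
Product: 7 (2S,3R)-2-methyl-3-(triethylsilyloxy)pentanal
Conditions: DIBAL-H, THF, −78 °C; aq. Rochelle salt
Reagents that add atoms: none
Why: Weinreb amide reduction stops at the aldehyde level because the N-methoxy chelate collapses only on work-up, and at −78 °C the α-centre is not epimerised (7 is used at once).

Step 5
Reactants: 7 aldehyde
Product: 8 (2E,4R,5R)-2,4-dimethyl-5-(triethylsilyloxy)hept-2-enal
Conditions: Ph3P=C(Me)CHO, toluene, 90 °C
Reagents that add atoms: 2-(triphenylphosphoranylidene)propanal, CC(C=O)=P(c1ccccc1)(c1ccccc1)c1ccccc1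
Why: Wittig olefination with the stabilised formyl ylide gives the (E)-trisubstituted enal (>20:1) directly at the aldehyde oxidation level, and 8 is much less reactive than 7, so homologation stops after one unit.

Step 6
Reactants: 8 enal
Product: 9 (2E,4E,6R,7R)-2,4,6-trimethyl-7-(triethylsilyloxy)nona-2,4-dienal
Conditions: Ph3P=C(Me)CHO (1.5 equiv), toluene, 110 °C, 36 h
Reagents that add atoms: 2-(triphenylphosphoranylidene)propanal, CC(C=O)=P(c1ccccc1)(c1ccccc1)c1ccccc1
Why: A second Wittig olefination with the same stabilised ylide adds the next C(Me)=CH unit, again E-selectively, with the higher temperature making up for the lower reactivity of the enal.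

Step 7
Reactants: 9 dienal
Product: 10 triethyl{[(3R,4R,5E,7E,9Z)-10-iodo-4,6,8-trimethylundeca-5,7,9-trien-3-yl]oxy}silane
Conditions: EtPPh3I, n-BuLi, THF, rt; I2, −78 °C; NaHMDS, −20 °C; 9, −78 °C, dark
Reagents that add atoms: ethyltriphenylphosphonium iodide, CC[P+](c1ccccc1)(c1ccccc1)c1ccccc1.[I-]; iodine, II
Why: Stork–Zhao-type olefination: the non-stabilised α-iodo ylide reacts under kinetic control and puts iodine cis to the dienyl chain (Z:E about 10:1), which fixes the geometry of the central alkene needed for ring closure.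

Step 8
Reactants: 11 propargyl alcohol
Product: 13 (E)-3-iodo-2-methylprop-2-en-1-ol, via (E)-alkenylalane 12 (not isolated)
Conditions: AlMe3 (3 equiv), Cp2ZrCl2 (25 mol %), CH2Cl2, 0 °C → rt; I2, THF, −30 → 0 °C; sat. aq. K2CO3
Reagents that add atoms: trimethylaluminium, C[Al](C)C; iodine, II
Why: Negishi zirconium-catalysed carboalumination adds Me and Al syn across the alkyne with Al at the terminus, and iodinolysis with retention gives only the E iodide.

Step 9
Reactants: 13 iodo allylic alcohol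
Product: 14 (E)-3-iodo-2-methylprop-2-enal
Conditions: MnO2, CH2Cl2, rt, dark
Reagents that add atoms: none
Why: MnO2 allylic oxidation gives the enal without touching the vinyl iodide or its geometry.

Step 10
Reactants: 14 iodo enal; 15 methyl 2-methyl-3-oxopentanoate
Product: 17 methyl (6E)-5-hydroxy-7-iodo-2,4,6-trimethyl-3-oxohept-6-enoate (diastereomer mixture), via sodium lithium dianion 16 (not isolated)
Conditions: 15, NaH, THF, 0 °C; n-BuLi, 0 °C; 14, −78 °C; sat. aq. NH4Cl
Reagents that add atoms: none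
Why: Weiler dianion aldol: the more basic γ-carbanion of 16 adds 1,2 to the enal at −78 °C, and the diastereomer mixture does not matter because all three sp3 centres become sp2 in steps 11 and 12.

Step 11
Reactants: 17 hydroxy keto ester
Product: 18 methyl (6E)-7-iodo-2,4,6-trimethyl-3,5-dioxohept-6-enoate
Conditions: Dess–Martin periodinane, CH2Cl2, rt
Reagents that add atoms: none
Why: Dess–Martin oxidation converts the allylic β-hydroxy ketone into the 3,5-diketo ester under mild, non-basic conditions that leave the vinyl iodide alone.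

Step 12
Reactants: 18 diketo ester
Product: 19 4-hydroxy-6-[(1E)-1-iodoprop-1-en-2-yl]-3,5-dimethyl-2H-pyran-2-one
Conditions: DBU, toluene, 60 °C; 1 M HCl
Reagents that add atoms: none
Why: Base-induced enol lactonisation: the C5 enolate oxygen attacks the methyl ester to close the six-membered ring with loss of methanol, and tautomerisation gives the 4-hydroxy-2-pyrone.

Step 13
Reactants: 19 hydroxy-α-pyrone
Product: 21 2-[(1E)-1-iodoprop-1-en-2-yl]-6-methoxy-3,5-dimethyl-4H-pyran-4-one, via 4-hydroxy-2-methoxypyrylium triflate 20 (not isolated)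
Conditions: MeOTf, CH2Cl2, rt; sat. aq. NaHCO3 wash
Reagents that add atoms: methyl trifluoromethanesulfonate, COS(=O)(=O)C(F)(F)F
Why: The hard methylating agent alkylates the most nucleophilic oxygen, the lactone carbonyl, to give pyrylium salt 20, which loses the 4-OH proton on the basic wash and so gives the 2-methoxy-4-pyrone and not the 4-methoxy-2-pyrone.

Step 14
Reactants: 21 pyrone vinyl iodide
Product: 22 2-methoxy-3,5-dimethyl-6-[(1E)-1-(4,4,5,5-tetramethyl-1,3,2-dioxaborolan-2-yl)prop-1-en-2-yl]-4H-pyran-4-one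
Conditions: B2pin2, PdCl2(dppf)·CH2Cl2 (5 mol %), KOAc, 1,4-dioxane, 80 °C
Reagents that add atoms: bis(pinacolato)diboron, CC1(C)OB(OC1(C)C)B1OC(C)(C)C(C)(C)O1
Why: Miyaura borylation replaces iodine by Bpin with retention of the E geometry and tolerates the pyrone.

Step 15
Reactants: 10 (Z)-trienyl iodide; 22 pyrone vinylboronate
Product: 24 2-methoxy-3,5-dimethyl-6-{(1R,6S)-1,3,5-trimethyl-6-[(2E,4R,5R)-4-methyl-5-(triethylsilyloxy)hept-2-en-2-yl]cyclohexa-2,4-dien-1-yl}-4H-pyran-4-one, via (2E,4Z,6E,8E)-tetraenyl pyrone 23 (not isolated)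
Conditions: PdCl2(dppf)·CH2Cl2 (10 mol %), K3PO4, degassed THF/H2O 10:1, 45 °C, dark; extractive work-up, then toluene, BHT (cat.), 90 °C, Ar, dark; SiO2, then normal-phase HPLC
Reagents that add atoms: none
Why: Suzuki–Miyaura coupling joins the two sp2 carbons with retention of both alkene geometries, and the (E,Z,E)-triene unit of 23 then closes by thermal disrotatory 6π electrocyclisation, which can only place pyrone and alkenyl chain cis; facial bias is small, so the (1R,6S) isomer 24 is separated from its (1S,6R) diastereomer, and this separation fixes the absolute configuration of the ring.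

Step 16
Reactants: 24 TES ether
Product: 25 2-{(1R,6S)-6-[(2E,4R,5R)-5-hydroxy-4-methylhept-2-en-2-yl]-1,3,5-trimethylcyclohexa-2,4-dien-1-yl}-6-methoxy-3,5-dimethyl-4H-pyran-4-one
Conditions: HF·pyridine, pyridine, THF, 0 °C → rt, dark
Reagents that add atoms: none
Why: Fluoride-driven Si–O cleavage of the labile TES ether in buffered medium leaves the methoxypyrone, the diene and all stereocentres untouched.

Step 17
Reactants: 25 alcohol
Product: 26 target, 2-methoxy-3,5-dimethyl-6-{(1R,6S)-1,3,5-trimethyl-6-[(2E,4R)-4-methyl-5-oxohept-2-en-2-yl]cyclohexa-2,4-dien-1-yl}-4H-pyran-4-one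
Conditions: Dess–Martin periodinane, CH2Cl2, 0 °C → rt, dark; aq. Na2S2O3/NaHCO3; short neutral SiO2 column
Reagents that add atoms: none
Why: Dess–Martin oxidation works without base, so the new β,γ-unsaturated ketone neither epimerises at C4′ nor moves its double bond into conjugation (A1,3 strain also keeps the C4′–H bond out of alignment).

## Compound list
1 | (S)-4-benzyl-3-propionyl-1,3-oxazolidin-2-one | CCC(=O)N1[C@@H](Cc2ccccc2)COC1=O | starting material
2 | propanal | CCC=O | starting material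
3 | (Z)-di-n-butylboron enolate of 1 (not isolated) | C/C=C(\OB(CCCC)CCCC)N1[C@@H](Cc2ccccc2)COC1=O | intermediate
4 | (S)-4-benzyl-3-[(2S,3R)-3-hydroxy-2-methylpentanoyl]-1,3-oxazolidin-2-one | CC[C@@H](O)[C@H](C)C(=O)N1[C@@H](Cc2ccccc2)COC1=O | intermediate
5 | (2S,3R)-3-hydroxy-N-methoxy-N,2-dimethylpentanamide | CC[C@@H](O)[C@H](C)C(=O)N(C)OC | intermediate
6 | (2S,3R)-N-methoxy-N,2-dimethyl-3-(triethylsilyloxy)pentanamide | CC[C@@H](O[Si](CC)(CC)CC)[C@H](C)C(=O)N(C)OC | intermediate
7 | (2S,3R)-2-methyl-3-(triethylsilyloxy)pentanal | CC[C@@H](O[Si](CC)(CC)CC)[C@H](C)C=O | intermediate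
8 | (2E,4R,5R)-2,4-dimethyl-5-(triethylsilyloxy)hept-2-enal | CC[C@@H](O[Si](CC)(CC)CC)[C@H](C)/C=C(\C)C=O | intermediate
9 | (2E,4E,6R,7R)-2,4,6-trimethyl-7-(triethylsilyloxy)nona-2,4-dienal | CC[C@@H](O[Si](CC)(CC)CC)[C@H](C)/C=C(\C)/C=C(\C)C=O | intermediate
10 | triethyl{[(3R,4R,5E,7E,9Z)-10-iodo-4,6,8-trimethylundeca-5,7,9-trien-3-yl]oxy}silane | CC[C@@H](O[Si](CC)(CC)CC)[C@H](C)/C=C(\C)/C=C(\C)/C=C(\I)C | intermediate
11 | propargyl alcohol | C#CCO | starting material
12 | (E)-3-(dimethylalumanyl)-2-methylprop-2-enyl dimethylaluminium alkoxide (not isolated) | C[Al](C)/C=C(\C)CO[Al](C)C | intermediate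
13 | (E)-3-iodo-2-methylprop-2-en-1-ol | I/C=C(\C)CO | intermediate
14 | (E)-3-iodo-2-methylprop-2-enal | I/C=C(\C)C=O | intermediate
15 | methyl 2-methyl-3-oxopentanoate | CCC(=O)C(C)C(=O)OC | starting material
16 | sodium lithium dianion (bis-enolate) of 15 (not isolated) | CC=C([O-])C(C)=C([O-])OC.[Na+].[Li+] | intermediate
17 | methyl (6E)-5-hydroxy-7-iodo-2,4,6-trimethyl-3-oxohept-6-enoate (diastereomer mixture) | I/C=C(\C)C(O)C(C)C(=O)C(C)C(=O)OC | intermediate
18 | methyl (6E)-7-iodo-2,4,6-trimethyl-3,5-dioxohept-6-enoate | I/C=C(\C)C(=O)C(C)C(=O)C(C)C(=O)OC | intermediate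
19 | 4-hydroxy-6-[(1E)-1-iodoprop-1-en-2-yl]-3,5-dimethyl-2H-pyran-2-one | I/C=C(\C)c1oc(=O)c(C)c(O)c1C | intermediate
20 | 4-hydroxy-2-[(1E)-1-iodoprop-1-en-2-yl]-6-methoxy-3,5-dimethylpyrylium triflate (not isolated) | I/C=C(\C)c1[o+]c(OC)c(C)c(O)c1C.[O-]S(=O)(=O)C(F)(F)F | intermediate
21 | 2-[(1E)-1-iodoprop-1-en-2-yl]-6-methoxy-3,5-dimethyl-4H-pyran-4-one | I/C=C(\C)c1oc(OC)c(C)c(=O)c1C | intermediate
22 | 2-methoxy-3,5-dimethyl-6-[(1E)-1-(4,4,5,5-tetramethyl-1,3,2-dioxaborolan-2-yl)prop-1-en-2-yl]-4H-pyran-4-one | CC1(C)OB(/C=C(\C)c2oc(OC)c(C)c(=O)c2C)OC1(C)C | intermediate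
23 | 2-methoxy-3,5-dimethyl-6-[(2E,4Z,6E,8E,10R,11R)-4,6,8,10-tetramethyl-11-(triethylsilyloxy)trideca-2,4,6,8-tetraen-2-yl]-4H-pyran-4-one (not isolated) | CC[C@@H](O[Si](CC)(CC)CC)[C@H](C)/C=C(\C)/C=C(\C)/C=C(/C)\C=C(/C)c1oc(OC)c(C)c(=O)c1C | intermediate
24 | 2-methoxy-3,5-dimethyl-6-{(1R,6S)-1,3,5-trimethyl-6-[(2E,4R,5R)-4-methyl-5-(triethylsilyloxy)hept-2-en-2-yl]cyclohexa-2,4-dien-1-yl}-4H-pyran-4-one | CC[C@@H](O[Si](CC)(CC)CC)[C@H](C)/C=C(\C)[C@H]1C(C)=CC(C)=C[C@@]1(C)c1oc(OC)c(C)c(=O)c1C | intermediate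
25 | 2-{(1R,6S)-6-[(2E,4R,5R)-5-hydroxy-4-methylhept-2-en-2-yl]-1,3,5-trimethylcyclohexa-2,4-dien-1-yl}-6-methoxy-3,5-dimethyl-4H-pyran-4-one | CC[C@@H](O)[C@H](C)/C=C(\C)[C@H]1C(C)=CC(C)=C[C@@]1(C)c1oc(OC)c(C)c(=O)c1C | intermediate
26 | 2-methoxy-3,5-dimethyl-6-{(1R,6S)-1,3,5-trimethyl-6-[(2E,4R)-4-methyl-5-oxohept-2-en-2-yl]cyclohexa-2,4-dien-1-yl}-4H-pyran-4-one (CNP0301958.2) | CCC(=O)[C@H](C)/C=C(\C)[C@H]1C(C)=CC(C)=C[C@@]1(C)c1oc(OC)c(C)c(=O)c1C | target

## Count and risks
Total step count: 17.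
Longest linear sequence: 10 steps (steps 1–7, then 15–17). The pyrone branch (steps 8–14, then 15–17) is equally long.

**Step 15.** This is the riskiest step. The coupling is hindered, and 23 could undergo a [1,7]-H shift instead of ring closure. The two cis diastereomers are expected in about equal amounts and may not separate as silyl ethers. Compounds 24–26 must also be kept in the dark under argon, since such dienes photoisomerise and add singlet oxygen.

The fallback sets out from 24 and comes back at 25.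
- The unseparated mixture of 24 and the (1S,6R) ring diastereomer of 24 F4 is desilylated as in step 16. This gives 25 together with the (1S,6R) ring diastereomer of 25 F5.
- The mixed alcohols are acylated (4-bromobenzoyl chloride, Et3N, DMAP, CH2Cl2) to the 4-bromobenzoate of 25 F6 and the 4-bromobenzoate of F5 F7.
- These UV-active, crystalline esters are separated by crystallisation or HPLC. Anomalous dispersion of bromine in an X-ray structure proves which one has the (1R,6S) ring.
- Methanolysis of F6 (K2CO3, MeOH, rt, where exchange at the pyrone OMe is degenerate) returns pure 25.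

**Step 7.** The iodo-olefination of a hindered dienal usually gives only moderate yield, together with some E isomer and some de-iodinated alkene.

The fallback sets out from 9 and comes back at 24.
- A boron-Wittig reaction of 9 with lithiated 1,1-bis(pinacolboryl)ethane (LiTMP, THF, 0 → −78 °C → rt) proceeds by syn B–O elimination, with the chain eclipsing the small Bpin rather than methyl.
- It gives 2-[(2E,4E,6E,8R,9R)-4,6,8-trimethyl-9-(triethylsilyloxy)undeca-2,4,6-trien-2-yl]-4,4,5,5-tetramethyl-1,3,2-dioxaborolane F3. Boron sits cis to the dienyl chain, so the spatial geometry is the same as in 10.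
- F3 is coupled with the pyrone iodide 21 under the conditions of step 15 to give 23 and then 24. The polarity of the coupling is reversed, and step 14 is no longer needed.

**Step 6.** The enal 8 is a sluggish acceptor, and the product 9 can be homologated once more by the formyl ylide.

The fallback sets out from 8 and comes back at 9.
- The ester ylide ethyl 2-(triphenylphosphoranylidene)propanoate (toluene, 80 °C) cannot over-react. It gives ethyl (2E,4E,6R,7R)-2,4,6-trimethyl-7-(triethylsilyloxy)nona-2,4-dienoate F1.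
- DIBAL-H (CH2Cl2, −78 °C) gives (2E,4E,6R,7R)-2,4,6-trimethyl-7-(triethylsilyloxy)nona-2,4-dien-1-ol F2.
- MnO2 (CH2Cl2, rt) oxidises F2 to 9. The detour costs two extra steps.

## Further compounds
F1 | step 6 | ethyl (2E,4E,6R,7R)-2,4,6-trimethyl-7-(triethylsilyloxy)nona-2,4-dienoate | CC[C@@H](O[Si](CC)(CC)CC)[C@H](C)/C=C(\C)/C=C(\C)C(=O)OCC
F2 | step 6 | (2E,4E,6R,7R)-2,4,6-trimethyl-7-(triethylsilyloxy)nona-2,4-dien-1-ol | CC[C@@H](O[Si](CC)(CC)CC)[C@H](C)/C=C(\C)/C=C(\C)CO
F3 | step 7 | 2-[(2E,4E,6E,8R,9R)-4,6,8-trimethyl-9-(triethylsilyloxy)undeca-2,4,6-trien-2-yl]-4,4,5,5-tetramethyl-1,3,2-dioxaborolane | CC[C@@H](O[Si](CC)(CC)CC)[C@H](C)/C=C(\C)/C=C(\C)/C=C(\B1OC(C)(C)C(C)(C)O1)C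
F4 | step 15 | (1S,6R) ring diastereomer of 24 | CC[C@@H](O[Si](CC)(CC)CC)[C@H](C)/C=C(\C)[C@@H]1C(C)=CC(C)=C[C@]1(C)c1oc(OC)c(C)c(=O)c1C
F5 | step 15 | (1S,6R) ring diastereomer of 25 | CC[C@@H](O)[C@H](C)/C=C(\C)[C@@H]1C(C)=CC(C)=C[C@]1(C)c1oc(OC)c(C)c(=O)c1C
F6 | step 15 | 4-bromobenzoate of 25 | CC[C@@H](OC(=O)c1ccc(Br)cc1)[C@H](C)/C=C(\C)[C@H]1C(C)=CC(C)=C[C@@]1(C)c1oc(OC)c(C)c(=O)c1C
F7 | step 15 | 4-bromobenzoate of F5 | CC[C@@H](OC(=O)c1ccc(Br)cc1)[C@H](C)/C=C(\C)[C@@H]1C(C)=CC(C)=C[C@]1(C)c1oc(OC)c(C)c(=O)c1C
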